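**Retrosynthetic overview**
1. Target ⇒ 2,13-diol + 3-methylbut-2-enoyl chloride (acylation of the secondary alcohol only, last step).
2. Diol ⇒ acyclic C20 hydroxy-tetraene bearing PhSO2 at C7: one Fe–H (MHAT) radical cascade closes ring A (C4–C5) first, then ring B (C9–C10); loss of PhSO2• writes the 7,8-alkene, and the C2 carbinol alone steers C5, C9 and C10.
3. Tetraene ⇒ C6–C7 alkylation of an allyl sulfone carbanion (C7–C16 half, carries C13) with an allylic chloride (C1–C6 half, carries C2).
4. C1–C6 half ⇒ (R)-epichlorohydrin + isopropenyl Grignard + acetylide, then carboalumination/CH2O and allylic chlorination.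
5. C7–C16 half ⇒ isoprene + PhSO2Cl (radical 1,4-addition), acetylacetone, catalytic asymmetric CH2 transfer (sets C13), sulfonium-ylide homologation to the vinyl carbinol.

Assumption: labdane numbering is used throughout (ring A C1–C5/C10, ring B C5–C10, side chain C11–C16); the target is (2R,5R,9R,10R,13S), an ent-labdane with trans ring fusion, equatorial 2-O and equatorial C9 side chain.

**Route**

Step 1
Reactants: 1 (R)-epichlorohydrin; 2 isopropenylmagnesium bromide
Product: 3 (2R)-1-chloro-4-methylpent-4-en-2-ol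
Conditions: CuI (10 mol %), THF, −40 → −20 °C; aq NH4Cl
Reagents that add atoms: none
Why: Cu-catalysed Grignard epoxide opening (SN2 at the unsubstituted CH2) leaves the C–O stereocentre untouched, so (R)-1 gives (R)-3, the future C2.

Step 2
Reactants: 3 (2R)-1-chloro-4-methylpent-4-en-2-ol; 4 lithium acetylide–ethylenediamine complex
Product: 6 (4R)-6-methylhept-6-en-1-yn-4-ol, via 2-(2-methylallyl)oxirane 5 (not isolated)
Conditions: 4 (3 equiv), DMSO, 0 °C → rt; aq NH4Cl
Reagents that add atoms: none
Why: the first equivalent of base closes the chlorohydrin to the volatile terminal epoxide (intramolecular Williamson), which acetylide opens at CH2 (SN2 epoxide opening); the carbinol carbon is never a reaction centre, so R is retained.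

Step 3
Reactants: 6 (4R)-6-methylhept-6-en-1-yn-4-ol
Product: 8 (2E,5R)-3,7-dimethylocta-2,7-diene-1,5-diol, via alkenyldimethylalane 7 (not isolated)
Conditions: Me3Al (3.5 equiv), Cp2ZrCl2 (25 mol %), CH2Cl2, 0 °C → rt; evaporate; n-BuLi (2.2 equiv), THF, −78 °C; (CH2O)n, −78 °C → rt; aq Rochelle salt
Reagents that add atoms: trimethylaluminium C[Al](C)C; paraformaldehyde C=O
Why: Negishi Zr-catalysed carboalumination adds Me–Al syn across the terminal alkyne with Me on the internal carbon (the aluminium alkoxide is tolerated, the 1,1-disubstituted alkene is inert), and the alanate is hydroxymethylated with retention, fixing the E-trisubstituted C5=C10 alkene.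

Step 4
Reactants: 8 (2E,5R)-3,7-dimethylocta-2,7-diene-1,5-diol
Product: 9 (4R,6E)-8-chloro-2,6-dimethylocta-1,6-dien-4-ol
Conditions: NCS (1.2 equiv), Me2S (1.3 equiv), CH2Cl2, −20 → 0 °C
Reagents that add atoms: N-chlorosuccinimide O=C1CCC(=O)N1Cl
Why: Corey–Kim chlorination converts only the primary allylic alcohol (chloride displaces its alkoxysulfonium salt by SN2, alkene geometry kept), while the secondary homoallylic alcohol is returned on work-up.

Step 5
Reactants: 10 isoprene
Product: 11 (E)-4-chloro-2-methyl-1-(phenylsulfonyl)but-2-ene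
Conditions: PhSO2Cl (1.0 equiv), isoprene (1.5 equiv), CuCl (5 mol %), Et3N·HCl (5 mol %), MeCN, 100 °C, sealed tube; crystallise
Reagents that add atoms: benzenesulfonyl chloride O=S(=O)(Cl)c1ccccc1
Why: Asscher–Vofsi Cu-catalysed atom-transfer radical addition: PhSO2• adds to C1 of isoprene to give the more substituted allyl radical, and Cl transfer at the open terminus gives the crystalline E-1,4-adduct.

Step 6
Reactants: 11 (E)-4-chloro-2-methyl-1-(phenylsulfonyl)but-2-ene; 12 acetylacetone
Product: 14 (5E)-6-methyl-7-(phenylsulfonyl)hept-5-en-2-one, via 3-allylated pentane-2,4-dione 13 (not isolated)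
Conditions: K2CO3 (1.2 equiv), NaI (10 mol %), EtOH, reflux
Reagents that add atoms: none
Why: C-alkylation of acetylacetone by the primary allylic chloride (SN2) followed by retro-Claisen deacetylation in the same pot gives the methyl ketone; carbonate is too weak to deprotonate the sulfone, so the E-allyl sulfone survives.

Step 7
Reactants: 14 (5E)-6-methyl-7-(phenylsulfonyl)hept-5-en-2-one
Product: 15 (2S)-2-methyl-2-[(3E)-4-methyl-5-(phenylsulfonyl)pent-3-en-1-yl]oxirane
Conditions: Me3S(O)I/NaH (1.2 equiv), La–Li3–tris(binaphthoxide) (LLB, 5 mol %; BINOL antipode that gives the S-epoxide), (2,4,6-(MeO)3C6H2)3P=O (5 mol %), 5 Å MS, THF, rt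
Reagents that add atoms: trimethylsulfoxonium iodide C[S+](C)(C)=O.[I-]
Why: catalytic asymmetric Corey–Chaykovsky epoxidation of a methyl ketone (La/Li–BINOLate with phosphine oxide): the bimetallic catalyst binds ketone and ylide and delivers CH2 to one carbonyl face (typically >90 % ee for alkyl methyl ketones), which sets C13.

Step 8
Reactants: 15 (2S)-2-methyl-2-[(3E)-4-methyl-5-(phenylsulfonyl)pent-3-en-1-yl]oxirane
Product: 16 (3S,6E)-3,7-dimethyl-8-(phenylsulfonyl)octa-1,6-dien-3-ol
Conditions: Me3S+ I− (3 equiv), n-BuLi (2.9 equiv), THF, −10 °C → rt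
Reagents that add atoms: trimethylsulfonium iodide C[S+](C)C.[I-]
Why: one-carbon homologation of an epoxide to an allylic alcohol with dimethylsulfonium methylide (ylide opens the CH2 terminus, then ylide-mediated loss of Me2S); the quaternary C–O bond is untouched, so S is retained, and the ylide is not basic enough to consume the sulfone.

Step 9
Reactants: 16 (3S,6E)-3,7-dimethyl-8-(phenylsulfonyl)octa-1,6-dien-3-ol; 9 (4R,6E)-8-chloro-2,6-dimethylocta-1,6-dien-4-ol
Product: 17 (3S,6E,8RS,10E,13R)-3,7,11,15-tetramethyl-8-(phenylsulfonyl)hexadeca-1,6,10,15-tetraene-3,13-diol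
Conditions: 16 (1.1 equiv), n-BuLi (2.2 equiv), THF–DMPU (6:1), −78 °C; add 9 pre-treated with LiHMDS (1.0 equiv, −78 °C); −78 → −30 °C; aq NH4Cl
Reagents that add atoms: none
Why: Julia/Biellmann-type α-alkylation of the lithiated allyl sulfone (alkoxide/carbanion dianion) by the primary allylic chloride (SN2) keeps both E-alkenes; the new sulfone-bearing centre (C7) forms as a mixture that is irrelevant because C7 becomes sp2 in the next step.

Step 10
Reactants: 17 (3S,6E,8RS,10E,13R)-3,7,11,15-tetramethyl-8-(phenylsulfonyl)hexadeca-1,6,10,15-tetraene-3,13-diol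
Product: 18 (2R,5R,9R,10R,13S)-labda-7,14-diene-2,13-diol
Conditions: Fe(acac)3 (0.5 equiv), PhSiH3 (2.0 equiv), EtOH/(CH2OH)2 (5:1), 5 mM, degassed, 60 °C
Reagents that add atoms: none
Why: Proposed new method: Fe–H transfers H• to the 1,1-disubstituted alkene to give the tertiary C4 radical, which closes 6-endo on C5 of the E-alkene through a chair with the C2–OH equatorial (an axial OH would clash with the axial C4 methyl), the resulting C10 radical closes 6-endo on C9 of the E-allyl sulfone through a second chair (trans-decalin, C9 chain equatorial), and the β-sulfonyl C8 radical expels PhSO2• to give only the 7,8-alkene, so C5, C9 and C10 are all set from C2; the closest known reactions are Fe(acac)3/PhSiH3 MHAT-initiated radical polyene cyclisations and radical addition–fragmentation on allyl sulfones.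

Step 11
Reactants: 18 (2R,5R,9R,10R,13S)-labda-7,14-diene-2,13-diol; 19 3-methylbut-2-enoyl chloride
Product: 20 (2R,5R,9R,10R,13S)-13-hydroxylabda-7,14-dien-2-yl 3-methylbut-2-enoate (CNP0252389.1)
Conditions: 19 (1.5 equiv), pyridine (5 equiv), DMAP (5 mol %), CH2Cl2, 0 °C → rt
Reagents that add atoms: none
Why: DMAP-catalysed acylation reacts only at the equatorial secondary alcohol because the tertiary allylic C13–OH is too hindered, and pyridine instead of a trialkylamine avoids vinylketene formation and deconjugation of the senecioate.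

**Compound list**
1 | (R)-epichlorohydrin | ClC[C@H]1CO1 | starting material
2 | isopropenylmagnesium bromide | CC(=C)[Mg]Br | starting material
3 | (2R)-1-chloro-4-methylpent-4-en-2-ol | ClC[C@H](O)CC(C)=C | intermediate
4 | lithium acetylide–ethylenediamine complex | [Li]C#C.NCCN | starting material
5 | (2R)-2-(2-methylprop-2-en-1-yl)oxirane | C=C(C)C[C@@H]1CO1 | intermediate
6 | (4R)-6-methylhept-6-en-1-yn-4-ol | C#CC[C@H](O)CC(C)=C | intermediate
7 | (1E,4R)-4-(dimethylalumanyloxy)-2,6-dimethylhepta-1,6-dien-1-yl(dimethyl)alane | C=C(C)C[C@@H](O[Al](C)C)C/C(C)=C/[Al](C)C | intermediate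
8 | (2E,5R)-3,7-dimethylocta-2,7-diene-1,5-diol | C=C(C)C[C@@H](O)C/C(C)=C/CO | intermediate
9 | (4R,6E)-8-chloro-2,6-dimethylocta-1,6-dien-4-ol | C=C(C)C[C@@H](O)C/C(C)=C/CCl | intermediate
10 | isoprene | C=CC(C)=C | starting material
11 | (E)-4-chloro-2-methyl-1-(phenylsulfonyl)but-2-ene | ClC/C=C(\C)CS(=O)(=O)c1ccccc1 | intermediate
12 | acetylacetone (pentane-2,4-dione) | CC(=O)CC(C)=O | starting material
13 | 3-[(2E)-3-methyl-4-(phenylsulfonyl)but-2-en-1-yl]pentane-2,4-dione | CC(=O)C(C/C=C(\C)CS(=O)(=O)c1ccccc1)C(C)=O | intermediate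
14 | (5E)-6-methyl-7-(phenylsulfonyl)hept-5-en-2-one | CC(=O)CC/C=C(\C)CS(=O)(=O)c1ccccc1 | intermediate
15 | (2S)-2-methyl-2-[(3E)-4-methyl-5-(phenylsulfonyl)pent-3-en-1-yl]oxirane | C[C@@]1(CO1)CC/C=C(\C)CS(=O)(=O)c2ccccc2 | intermediate
16 | (3S,6E)-3,7-dimethyl-8-(phenylsulfonyl)octa-1,6-dien-3-ol | C=C[C@@](C)(O)CC/C=C(\C)CS(=O)(=O)c1ccccc1 | intermediate
17 | (3S,6E,8RS,10E,13R)-3,7,11,15-tetramethyl-8-(phenylsulfonyl)hexadeca-1,6,10,15-tetraene-3,13-diol | C=C(C)C[C@@H](O)C/C(C)=C/CC(S(=O)(=O)c1ccccc1)/C(C)=C/CC[C@](C)(O)C=C | intermediate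
18 | (2R,5R,9R,10R,13S)-labda-7,14-diene-2,13-diol | C=C[C@@](C)(O)CC[C@@H]1C(C)=CC[C@@H]2C(C)(C)C[C@@H](O)C[C@@]12C | intermediate
19 | 3-methylbut-2-enoyl chloride | CC(C)=CC(=O)Cl | starting material
20 | (2R,5R,9R,10R,13S)-13-hydroxylabda-7,14-dien-2-yl 3-methylbut-2-enoate | C=C[C@@](C)(O)CC[C@@H]1C(C)=CC[C@@H]2C(C)(C)C[C@@H](OC(=O)C=C(C)C)C[C@@]12C | target

**Totals**
Total steps: 11. Longest linear sequence: 7 (steps 1–4 or 5–8, then 9–11).

**Steps most likely to fail**

Step 10. The vinyl group of the tertiary allylic alcohol can take up H• in competition with the 1,1-disubstituted alkene. The C7 epimer whose sulfone sits pseudo-equatorial may also be reduced at C8 before it fragments. The fallback sets out from 15 (with 9) and comes back at 18, keeping the vinyl group latent as the epoxide during the radical step. Epoxide 15 is lithiated (n-BuLi 1.05 equiv, THF–DMPU, −78 °C; the carbanion cannot open its own epoxide because the ring would contain the E-alkene) and alkylated with the lithium alkoxide of 9 to give the epoxy-triene sulfone F1. The same Fe(acac)3/PhSiH3 cascade, now with a single terminal alkene, gives the 13,14-epoxy-15-norlabd-7-en-2-ol F2. Me3S+ I−/n-BuLi then converts the epoxide of F2 into the vinyl carbinol 18.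

Step 9. The free hydroxyl groups can quench the carbanion or be O-alkylated, and the hydroxy allylic chloride is sensitive. The fallback sets out from 9 and comes back at 17. TBSCl/imidazole (DMF) turns 9 into the silyl ether F3, which has no acidic proton and no competing alkoxide. The dianion of 16 is alkylated with F3 to the mono-silylated tetraene sulfone F4, and TBAF (THF, 0 °C) removes the silyl group to give 17.

Step 7. The enantioselectivity for this functionalised methyl ketone is unproven, and the basic La catalyst may be slowed by the sulfone. The fallback sets out from 14 and comes back at 16 by a reagent-controlled Sharpless route. Horner–Wadsworth–Emmons reaction of 14 with triethyl phosphonoacetate/NaH gives the (2E)-dienoate F5 (the minor 2Z isomer is removed by chromatography). DIBAL-H reduces it to the allylic alcohol F6. Sharpless epoxidation (Ti(Oi-Pr)4, L-(+)-DET, t-BuOOH, 4 Å MS, −20 °C) gives the (2S,3S)-epoxy alcohol F7. I2/PPh3/imidazole gives the epoxy iodide F8, and Zn dust in refluxing EtOH opens it reductively to the tertiary allylic alcohol 16 with C13 untouched.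

Further compounds
F1 | step 10 | (4R,6E,9RS,10E)-2,6,10-trimethyl-13-[(2S)-2-methyloxiran-2-yl]-9-(phenylsulfonyl)trideca-1,6,10-trien-4-ol | C=C(C)C[C@@H](O)C/C(C)=C/CC(S(=O)(=O)c1ccccc1)/C(C)=C/CC[C@@]2(C)CO2
F2 | step 10 | (2R,5R,9R,10R,13S)-13,14-epoxy-15-norlabd-7-en-2-ol | C[C@@]3(CO3)CC[C@@H]1C(C)=CC[C@@H]2C(C)(C)C[C@@H](O)C[C@@]12C
F3 | step 9 | tert-butyl{[(4R,6E)-8-chloro-2,6-dimethylocta-1,6-dien-4-yl]oxy}dimethylsilane | C=C(C)C[C@@H](O[Si](C)(C)C(C)(C)C)C/C(C)=C/CCl
F4 | step 9 | (3S,6E,8RS,10E,13R)-13-(tert-butyldimethylsilyloxy)-3,7,11,15-tetramethyl-8-(phenylsulfonyl)hexadeca-1,6,10,15-tetraen-3-ol | C=C(C)C[C@@H](O[Si](C)(C)C(C)(C)C)C/C(C)=C/CC(S(=O)(=O)c1ccccc1)/C(C)=C/CC[C@](C)(O)C=C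
F5 | step 7 | ethyl (2E,6E)-3,7-dimethyl-8-(phenylsulfonyl)octa-2,6-dienoate | CCOC(=O)/C=C(\C)CC/C=C(\C)CS(=O)(=O)c1ccccc1
F6 | step 7 | (2E,6E)-3,7-dimethyl-8-(phenylsulfonyl)octa-2,6-dien-1-ol | OC/C=C(\C)CC/C=C(\C)CS(=O)(=O)c1ccccc1
F7 | step 7 | {(2S,3S)-3-methyl-3-[(3E)-4-methyl-5-(phenylsulfonyl)pent-3-en-1-yl]oxiran-2-yl}methanol | OC[C@@H]1O[C@@]1(C)CC/C=C(\C)CS(=O)(=O)c2ccccc2
F8 | step 7 | (2R,3S)-2-(iodomethyl)-3-methyl-3-[(3E)-4-methyl-5-(phenylsulfonyl)pent-3-en-1-yl]oxirane | IC[C@@H]1O[C@@]1(C)CC/C=C(\C)CS(=O)(=O)c2ccccc2
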